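**Plan**

1. The target is an achiral ester. Its acyl chain is numbered C1 (ester carbonyl) to C21. Retrosynthetically an oxygen is put back on C3 (alkane ← C2=C3 enoate ← C3 carbinol ← C3 ketone), and the C2–C3 bond of the resulting β-keto ester is cut first.
2. The enabling feature is the C1–C2 acetate unit. C2 lies α to the ester carbonyl C1, so C1–C2 can come from a malonate half-ester that already carries the O–CH2CH2–phenyl group, and C3–C21 is nonadecanoic acid. The benzene ring is the only ring, it is a spectator, and no ring is formed.
3. The remaining cuts are the C1–O bond of the half-ester (Meldrum's acid + 2-phenylethanol) and the acyl–N bond of the C19 imidazolide (acid + CDI).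
4. Forward: the two fragments are made in parallel and joined at C2–C3 by a magnesium-mediated decarboxylative Claisen condensation. C3 is then taken down by ketone reduction, mesylate elimination and alkene hydrogenation.
5. Stereochemistry: the target has none. The C3 carbinol is made racemic on purpose and erased by elimination, and the enoate geometry is erased by hydrogenation.

Key step: step 3

Assumption: the target has no stereocentre and no C=C bond, so "single enantiomer" is read as the one achiral structure drawn, and racemic intermediates are adequate.

**Route**

Step 1
Reactants: 1 Meldrum's acid (2,2-dimethyl-1,3-dioxane-4,6-dione); 2 2-phenylethanol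
Product: 3 3-oxo-3-(2-phenylethoxy)propanoic acid (mono-phenethyl malonate)
Conditions: 1 (1.0 equiv), 2 (1.0 equiv), toluene, 105 °C, acetone distilled off; extraction into aq. NaHCO3, acidification to pH 2, EtOAc
Reagents that add atoms: none
Why: Thermal alcoholysis of Meldrum's acid (ring-opening acyl substitution at the activated cyclic acylal, then loss of acetone) should stop at the half-ester because the carboxylic acid that is unveiled is no acylating agent, and bicarbonate extraction separates acid 3 from neutral material.

Step 2
Reactants: 4 nonadecanoic acid
Product: 5 1-nonadecanoylimidazole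
Conditions: CDI (1.05 equiv), dry THF, rt → 40 °C until gas evolution ends; evaporation under N2, crude solid (contains one equivalent of imidazole) taken on
Reagents that add atoms: 1,1'-carbonyldiimidazole (CDI), O=C(n1ccnc1)n1ccnc1
Why: Acyl imidazolide formation with CDI runs through the mixed carbonic anhydride and is driven by loss of CO2, and the saturated acid has no other reactive site, so the activated C19 acyl donor should form cleanly.

Step 3
Reactants: 3 mono-phenethyl malonate; 5 1-nonadecanoylimidazole
Product: 8 2-phenylethyl 3-oxoheneicosanoate, via chloromagnesium malonate dianion 6 (not isolated), via acylmalonic half-ester 7 (not isolated)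
Conditions: 3 (2.0 equiv), i-PrMgCl (4.0 equiv), THF, 0 °C → rt, 1 h; then 5 (1.0 equiv) in THF, rt → 40 °C, 12 h; 1 M HCl, rt (CO2 evolution); EtOAc, NaHCO3 wash
Reagents that add atoms: none
Why: Two equivalents of Grignard base remove the carboxyl and the C2 protons of 3 to give the chelated enolate–carboxylate 6, whose carbon adds to the imidazolide carbonyl of 5 and expels imidazolide (addition–elimination) to give the magnesium chelate of acylmalonate 7; acidification frees the β-keto acid, which loses CO2 through a six-membered transition state and leaves the new C2–C3 bond of 8. The closest known reaction type is the decarboxylative Claisen condensation of magnesium malonate half-esters with acyl imidazolides, the laboratory counterpart of the ketosynthase step of fatty acid biosynthesis. No ring is closed and no stereocentre is created. The step needs C- rather than O-acylation and a single acylation: the six-membered magnesium chelate of 6 leaves carbon as the nucleophilic site, the product chelate of 7 is a deactivated tricarbonyl anion that is not acylated again, and the final loss of CO2 is irreversible. The saturated C18 chain of 5 offers no second electrophilic site, and the phenethyl ester is spared because the Grignard reagent is consumed by two fast deprotonations at 0 °C before 5 is added. The excess of 6 also absorbs the N–H of the imidazole that accompanies 5.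

Step 4
Reactants: 8 2-phenylethyl 3-oxoheneicosanoate
Product: 9 2-phenylethyl 3-hydroxyheneicosanoate (racemic at C3)
Conditions: NaBH4 (0.5 equiv), THF/i-PrOH 4:1, −10 → 0 °C; sat. aq. NH4Cl
Reagents that add atoms: none
Why: Chemoselective borohydride reduction of the ketone of a β-keto ester (the ketoreductase counterpart) should leave the far less electrophilic ester alone at low temperature with a limited hydride charge and a hindered alcohol cosolvent, and the new C3 stereocentre is deliberately formed racemic because step 5 destroys it.

Step 5
Reactants: 9 2-phenylethyl 3-hydroxyheneicosanoate
Product: 11 2-phenylethyl (E)-heneicos-2-enoate, via β-mesyloxy ester 10 (not isolated)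
Conditions: MsCl (1.3 equiv), Et3N (1.5 equiv), CH2Cl2, 0 °C; then DBU (2.0 equiv), 0 °C → rt
Reagents that add atoms: none
Why: O-Mesylation followed by base-mediated E1cB elimination of the β-sulfonyloxy ester (the dehydratase counterpart) is driven by conjugation with the ester and should favour the (E)-2-enoate, while any Z or β,γ isomer converges on the same product in step 6.

Step 6
Reactants: 11 2-phenylethyl (E)-heneicos-2-enoate
Product: 12 2-phenylethyl heneicosanoate (phenylethyl n-heneicosanoate)
Conditions: H2 (1 atm), 10% Pd/C, EtOAc, rt
Reagents that add atoms: none
Why: Heterogeneous catalytic hydrogenation of the conjugated C=C bond (the enoyl reductase counterpart) is fast over Pd/C at 1 atm, whereas the arene is inert under these conditions and the homobenzylic O–CH2 bond, unlike a benzylic one, is not hydrogenolysed.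

**Compound list**

1 | Meldrum's acid (2,2-dimethyl-1,3-dioxane-4,6-dione) | CC1(C)OC(=O)CC(=O)O1 | starting material
2 | 2-phenylethanol | OCCc1ccccc1 | starting material
3 | 3-oxo-3-(2-phenylethoxy)propanoic acid (mono-phenethyl malonate) | OC(=O)CC(=O)OCCc1ccccc1 | intermediate
4 | nonadecanoic acid | CCCCCCCCCCCCCCCCCCC(=O)O | starting material
5 | 1-nonadecanoylimidazole | CCCCCCCCCCCCCCCCCCC(=O)n1ccnc1 | intermediate
6 | bis(chloromagnesium) enolate–carboxylate of 3 (chloromagnesium malonate dianion, formed in the flask) | Cl[Mg]OC(=O)C=C(O[Mg]Cl)OCCc1ccccc1 | intermediate
7 | 2-nonadecanoylmalonic acid mono(2-phenylethyl) ester (acylmalonic half-ester, drawn as the free acid; formed in the flask) | CCCCCCCCCCCCCCCCCCC(=O)C(C(=O)O)C(=O)OCCc1ccccc1 | intermediate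
8 | 2-phenylethyl 3-oxoheneicosanoate | CCCCCCCCCCCCCCCCCCC(=O)CC(=O)OCCc1ccccc1 | intermediate
9 | 2-phenylethyl 3-hydroxyheneicosanoate (racemic) | CCCCCCCCCCCCCCCCCCC(O)CC(=O)OCCc1ccccc1 | intermediate
10 | 2-phenylethyl 3-(methanesulfonyloxy)heneicosanoate (racemic; formed in the flask) | CCCCCCCCCCCCCCCCCCC(CC(=O)OCCc1ccccc1)OS(C)(=O)=O | intermediate
11 | 2-phenylethyl (E)-heneicos-2-enoate | CCCCCCCCCCCCCCCCCC/C=C/C(=O)OCCc1ccccc1 | intermediate
12 | 2-phenylethyl heneicosanoate | CCCCCCCCCCCCCCCCCCCCC(=O)OCCc1ccccc1 | target

**Step count**

Total steps: 6. Longest linear sequence: 5 steps (step 1 or step 2, then steps 3 to 6).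

**Steps most likely to fail**

Step 3. The C-acylation may stall if the basic dianion is protonated by imidazole or adventitious moisture faster than it is acylated, and Grignard reagent left over from incomplete deprotonation may add to the phenethyl ester. The fallback sets out from 4 and returns to the route at 8. Nonadecanoic acid 4 is condensed with Meldrum's acid 1 (DCC, DMAP, CH2Cl2, 0 °C → rt) to give the C-acylated Meldrum's acid 5-(1-hydroxynonadecylidene)-2,2-dimethyl-1,3-dioxane-4,6-dione F1. Heating this with 2-phenylethanol 2 in toluene at reflux should release the acylketene, which the alcohol traps with loss of acetone and CO2 to give 8. The same C2–C3 bond is made from a malonate carbon nucleophile, but the decarboxylative step is neutral and thermal and involves no magnesium enolate.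

Step 5. Elimination of the mesylate may be incomplete, chloride may displace the sulfonate, or the base may trigger side reactions at the acidic C2 position that consume the ester. The fallback sets out from 9 and returns at 12, so it also bypasses 11 and step 6. The alcohol 9 is acylated (phenyl chlorothionoformate, pyridine, cat. DMAP, CH2Cl2, 0 °C → rt) to give 2-phenylethyl 3-[(phenoxycarbonothioyl)oxy]heneicosanoate F2. A Barton–McCombie deoxygenation (Bu3SnH, AIBN, toluene, 90 °C) should then replace the C3 oxygen by hydrogen through the secondary C3 radical, with no base and no alkene intermediate.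

Step 4. Reduction may run on past the hydroxy ester, because the chelated β-alkoxide can deliver hydride to the ester and give the 1,3-diol, and alkoxide formed in the medium may exchange the phenethyl ester with the alcohol cosolvent. The fallback sets out from 8 and returns at 12, bypassing steps 4 to 6. The ketone of 8 is converted (1,2-ethanedithiol, BF3·OEt2, CH2Cl2, rt) into the dithiolane 2-phenylethyl 2-(2-octadecyl-1,3-dithiolan-2-yl)acetate F3. A Mozingo desulfurisation (Raney nickel, THF, 50 °C) should then give the methylene compound directly, with no hydride reagent and no alkoxide in contact with the ester.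

**Further compounds**

F1 | step 3 | 5-(1-hydroxynonadecylidene)-2,2-dimethyl-1,3-dioxane-4,6-dione | CCCCCCCCCCCCCCCCCCC(O)=C1C(=O)OC(C)(C)OC1=O
F2 | step 5 | 2-phenylethyl 3-[(phenoxycarbonothioyl)oxy]heneicosanoate (racemic) | CCCCCCCCCCCCCCCCCCC(CC(=O)OCCc1ccccc1)OC(=S)Oc1ccccc1
F3 | step 4 | 2-phenylethyl 2-(2-octadecyl-1,3-dithiolan-2-yl)acetate | CCCCCCCCCCCCCCCCCCC1(CC(=O)OCCc2ccccc2)SCCS1
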